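45.0% of the G charged stood as J at Friday's last reading, against 42.4% at Saturday's, though Friday's flask held 1.47 times the Q. I had to stretch that small step to Sunday.

| setting | Saturday's | Friday's | Monday's | Sunday's |
|---|---|---|---|---|
| G | 100 mM | 100 mM | 100 mM | 100 mM |
| Q | 150 mM | 220 mM | 150 mM | 310 mM |
| J |  |  | 30.0 mM |  |
| time |  |  |  | 4.9 h |

| run | time / h | [J] / mM |
|---|---|---|
| Saturday's run | 0.98 | 11.4 |
| Saturday's run | 2.0 | 26.7 |
| Saturday's run | 2.9 | 35.0 |
| Saturday's run | 3.9 | 40.3 |
| Saturday's run | 4.9 | 42.4 |
| Friday's run | 0.98 | 14.3 |
| Friday's run | 2.0 | 30.3 |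
| Friday's run | 2.9 | 38.8 |
| Friday's run | 3.9 | 42.3 |
| Friday's run | 4.9 | 45.0 |
| Monday's run | 0.98 | 39.3 |
| Monday's run | 2.0 | 52.3 |
| Monday's run | 2.9 | 58.5 |
| Monday's run | 3.9 | 63.1 |
| Monday's run | 4.9 | 62.9 |

(scatter of a reading: 0.5 mM)

- reaction order in [Q] at the outset, round the charge of the Saturday's run, defined at two percent of the G turned into J
- J in the Sunday's run at 4.9 h, as a share of the G charged

- Overall: G + Q -> J.
- Constant volume, constant temperature.
- "The second partner" is Q.
- An order is taken over about fifteen percent of the charge, up and down.

G, the limiting reagent, was charged at less than Q on Saturday, so I wrote its balance in shares of the charge: in a flask charged without J, the share in J plus the share left or gone elsewhere makes one. I assumed that a path taking no Q competes for G, so that the share in J at a given time rises as Q/(Q + K). The last readings of Saturday and Friday put 33.3 mM on K, the Q half-point, the Q charge at which the share in J stands at 0.5 of its ceiling.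

Which inputs did this lean on? The G charge was 100 mM on Saturday, Friday and Sunday alike, and Monday's flask, with Saturday's Q, adds no new point on the Q scale. A Friday reading high by one scatter, 0.500% of the charge, moved K to 40.9 mM and Sunday's share to 47.7%. The same error on Saturday gave 25.8 mM and 46.4%. On this form, the local order in Q at Sunday's charge was 0.0970.

So I took 46.8%, a figure that Friday's error moves more than Saturday's. For the order, the Friday and Saturday readings at 0.98 h gave me an apparent 0.592, give or take 0.146, read with Saturday's flask already at 11.4% in J and so past the mark asked.

The forecast gave 0.7 and 47%, its Sunday share from “a power law or saturation in Q”. Both stand above mine.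

The flask gave 46.3% on Sunday and an order of 0.46, lower than the forecast's, with Friday's rate at 1.2 times Saturday's at the mark asked.

    G ⇌ E + L (0.3046 h⁻¹, 4.536 M⁻¹ h⁻¹)
    E + Q → J (10.58 M⁻¹ h⁻¹)
    G → Vy (0.1321 h⁻¹)
    J → Ez (0.07668 h⁻¹)

Sunday's share stood 0.50 percentage points under the figure from my half-point. Monday's flask had Saturday's Q, so my form with K gave it the share read on Saturday, 42.4%, as made from G. Monday's last reading was 62.9% of the G charge, which on that form left 20.5% for the 30.0% of J charged.

The earlier runs and the new flask were generated by integration from invented constants; noise was put on by code.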